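**Plan**

1. Retrosynthesis: the three O–CH2OCH3 bonds are cut first (global deprotection). The next cut is the C2–C1′ bond between pyranone ring C and benzo ring B, which gives chromone 9 (C2–H) and chromene 7 (C6–H, the later C1′), neither carrying a halogen or a metal. Ring D of 7 is then cut at O1–C2 and C4–C4a, back to a 1,1-dimethylpropargyl ether of mono-protected catechol.
2. Forward: ring D is closed onto ring B first (Claisen, hydrogen shift and oxa-6π cascade, steps 1–3). Rings A and C come ready-made as 5,7-dihydroxychromone (step 4). The two bicycles are joined in one flask (step 5) and the three MOM groups are removed (step 6).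
3. Enabling feature: ring B is 1,2,3-trisubstituted (C4a, C8a, C8), so C6–H is its only aryl C–H flanked by two hydrogens, and sterically governed iridium borylation should go there. C2 of ring C is the β-carbon of the vinylogous ester O1–C2=C3–C4=O, so an aryl-palladium species delivers its aryl group there and the C2 hydrogen is then lost.
4. Stereochemistry: the target has no stereocentre. Its only non-aromatic C=C (C3=C4 of ring D) is cis by ring constraint, so nothing has to be set.

Key step: step 5

Remark on the chemistry: alkali-metal and titanium phenoxides formed by deprotonation are treated as salt forms of the parent phenols, not as separate intermediates.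

**Step 1**
Reactants: 1 catechol (benzene-1,2-diol)
Product: 2 2-(methoxymethoxy)phenol
Conditions: NaH (1.0 equiv), THF/DMF, 0 °C; MOMCl (1.0 equiv), 0 °C to rt
Reagents that add atoms: chloromethyl methyl ether (MOMCl), COCCl
Why: Williamson-type O-alkylation with an α-chloro ether; one equivalent of base gives the hydrogen-bonded monosodium catecholate and the second OH is far less acidic, so the mono-ether should predominate and can be separated from diether and catechol by base extraction and chromatography.

**Step 2**
Reactants: 2 2-(methoxymethoxy)phenol; 3 3-chloro-3-methylbut-1-yne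
Product: 4 1-(methoxymethoxy)-2-[(2-methylbut-3-yn-2-yl)oxy]benzene
Conditions: K2CO3 (2 equiv), KI (0.2 equiv), CuI (copper monoiodide, 2 mol %), acetone, 60 °C, N2
Reagents that add atoms: none
Why: copper-assisted etherification of a phenoxide with a tertiary propargylic chloride, the standard entry to aryl 1,1-dimethylpropargyl ethers, under basic conditions that leave the MOM acetal untouched.

**Step 3**
Reactants: 4 1-(methoxymethoxy)-2-[(2-methylbut-3-yn-2-yl)oxy]benzene
Product: 7 8-(methoxymethoxy)-2,2-dimethyl-2H-chromene, via allenylphenol 5 (not isolated), via ortho-quinone methide 6 (not isolated)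
Conditions: o-xylene, 145 °C, N2
Reagents that add atoms: none
Why: thermal aryl propargyl ether Claisen rearrangement, in which the [3,3] shift can only go to the one free ortho carbon (the other carries OMOM) and after enolization gives allenylphenol 5, whose 1,5-hydrogen shift gives quinone methide 6 that closes ring D by oxa-6π electrocyclization.

**Step 4**
Reactants: 8 5,7-dihydroxy-4H-chromen-4-one
Product: 9 5,7-bis(methoxymethoxy)-4H-chromen-4-one
Conditions: NaH (2.4 equiv), DMF, 0 °C; MOMCl (2.4 equiv), 0 °C to rt
Reagents that add atoms: chloromethyl methyl ether (MOMCl), COCCl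
Why: Williamson-type acetal formation on both phenoxides; the strong base breaks the hydrogen bond of the peri 5-OH to the C4 carbonyl, and the non-nucleophilic hydride spares the base-sensitive pyranone ring.

**Step 5**
Reactants: 7 8-(methoxymethoxy)-2,2-dimethyl-2H-chromene; 10 bis(pinacolato)diboron; 9 5,7-bis(methoxymethoxy)-4H-chromen-4-one
Product: 12 5,7-bis(methoxymethoxy)-2-[8-(methoxymethoxy)-2,2-dimethyl-2H-chromen-6-yl]-4H-chromen-4-one, via aryl pinacol boronate 11 (not isolated)
Conditions: (a) [Ir(OMe)(cod)]2 (1.5 mol %), 4,4′-di-tert-butyl-2,2′-bipyridine (3 mol %), 10 (0.55 equiv), THF, 60 °C; volatiles removed in vacuo; (b) 9 (1.5 equiv), Pd(O2CCF3)2 (10 mol %), 5-nitro-1,10-phenanthroline (20 mol %), DMSO, O2 (1 atm), 90 °C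
Reagents that add atoms: none
Why: In stage (a) the bipyridine-ligated tris(boryl) complex of trivalent iridium cleaves the least hindered aryl C–H bond, and since C5–H lies next to ring-fusion carbon C4a and C7–H next to C8–OMOM, only C6–H is flanked by two hydrogens and boronate 11 should form there, while the vinyl C3–H and C4–H bonds of ring D are shielded by the quaternary C2 and the peri C5–H. In stage (b) 11 transfers its aryl group to a hydroxo or peroxo complex of divalent palladium formed under O2 without added base, the aryl-palladium adds syn across C2=C3 of 9 with the aryl group on C2 (the β-carbon of the vinylogous ester) and palladium on C3 as the enolate, isomerization through the oxygen-bound enolate allows syn β-hydride elimination of the C2 hydrogen to restore the pyranone, and O2 reoxidizes zerovalent palladium. The closest known reaction types are one-pot iridium C–H borylation and cross-coupling sequences and the oxidative boron-Heck arylation of chromones with arylboron reagents to flavones. No ring is closed and no stereocentre is created. The step needs site selectivity on ring B (secured by the steric pattern above), regioselectivity on ring C (secured by the enone polarization, which directs the aryl group to C2 only), and chemoselectivity of the aryl-palladium for the electron-poor C2=C3 bond of 9 over the hindered, electron-rich C3=C4 bond of ring D and over homocoupling (secured by the excess of 9 and by charging 10 at just over half an equivalent so that no diboron reaches stage (b)).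

**Step 6**
Reactants: 12 5,7-bis(methoxymethoxy)-2-[8-(methoxymethoxy)-2,2-dimethyl-2H-chromen-6-yl]-4H-chromen-4-one
Product: 13 Yinyanghuo E [5,7-dihydroxy-2-(8-hydroxy-2,2-dimethyl-2H-chromen-6-yl)-4H-chromen-4-one]
Conditions: 3 M aq. HCl, MeOH/THF, 50 °C
Reagents that add atoms: none
Why: acid-catalysed transacetalization of the three aryl MOM ethers to methanol (the acetal carbon leaves as dimethoxymethane), the usual end game for MOM-protected pyranoflavonoids, under dilute acid that the 2,2-dimethyl-2H-chromene alkene should tolerate.

**Compound list**

1 | catechol (benzene-1,2-diol) | Oc1ccccc1O | starting material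
2 | 2-(methoxymethoxy)phenol | COCOc1ccccc1O | intermediate
3 | 3-chloro-3-methylbut-1-yne | C#CC(C)(C)Cl | starting material
4 | 1-(methoxymethoxy)-2-[(2-methylbut-3-yn-2-yl)oxy]benzene | COCOc1ccccc1OC(C)(C)C#C | intermediate
5 | 2-(methoxymethoxy)-6-(3-methylbuta-1,2-dien-1-yl)phenol (allenylphenol, formed in the flask) | COCOc1cccc(C=C=C(C)C)c1O | intermediate
6 | (6Z)-2-(methoxymethoxy)-6-(3-methylbut-2-en-1-ylidene)cyclohexa-2,4-dien-1-one (ortho-quinone methide, formed in the flask) | CC(C)=C/C=C1/C=CC=C(OCOC)C1=O | intermediate
7 | 8-(methoxymethoxy)-2,2-dimethyl-2H-chromene | CC1(C)C=Cc2cccc(OCOC)c2O1 | intermediate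
8 | 5,7-dihydroxy-4H-chromen-4-one | O=c1ccoc2cc(O)cc(O)c12 | starting material
9 | 5,7-bis(methoxymethoxy)-4H-chromen-4-one | O=c1ccoc2cc(OCOC)cc(OCOC)c12 | intermediate
10 | bis(pinacolato)diboron | CC1(C)OB(OC1(C)C)B1OC(C)(C)C(C)(C)O1 | starting material
11 | 2-[8-(methoxymethoxy)-2,2-dimethyl-2H-chromen-6-yl]-4,4,5,5-tetramethyl-1,3,2-dioxaborolane (formed in the flask) | CC1(C)C=Cc2cc(B3OC(C)(C)C(C)(C)O3)cc(OCOC)c2O1 | intermediate
12 | 5,7-bis(methoxymethoxy)-2-[8-(methoxymethoxy)-2,2-dimethyl-2H-chromen-6-yl]-4H-chromen-4-one | CC1(C)C=Cc2cc(-c3cc(=O)c4c(OCOC)cc(OCOC)cc4o3)cc(OCOC)c2O1 | intermediate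
13 | Yinyanghuo E, 5,7-dihydroxy-2-(8-hydroxy-2,2-dimethyl-2H-chromen-6-yl)-4H-chromen-4-one | CC1(C)C=Cc2cc(-c3cc(=O)c4c(O)cc(O)cc4o3)cc(O)c2O1 | target

**Step count and risks**

Total step count: 6. Longest linear sequence: 5 steps (steps 1, 2, 3, 5, 6); step 4 is a one-step side branch.

Steps most likely to fail:

**Step 5.** Several processes could go wrong:
- borylation may leak to the vinyl C–H bonds, or an iridium hydride may add across the ring D alkene;
- boron-to-palladium transfer from the pinacol ester may be slow without base;
- the aryl-palladium may be lost to oxidative homocoupling or to Heck-type capture by the ring D alkene;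
- the palladium enolate may be protonated without dehydrogenation.

The fallback avoids both C–H events and uses a Negishi coupling. It sets out from 2 (using 3 and 9 as before) and comes back at 12. Compound 2 is brominated para to its free OH, the stronger donor (NBS, MeCN, 0 °C), to give 4-bromo-2-(methoxymethoxy)phenol F1. Etherification with 3 under the conditions of step 2 gives 4-bromo-2-(methoxymethoxy)-1-[(2-methylbut-3-yn-2-yl)oxy]benzene F2. Heating as in step 3 takes F2 through 4-bromo-2-(methoxymethoxy)-6-(3-methylbuta-1,2-dien-1-yl)phenol F3 and (6Z)-4-bromo-2-(methoxymethoxy)-6-(3-methylbut-2-en-1-ylidene)cyclohexa-2,4-dien-1-one F4 to 6-bromo-8-(methoxymethoxy)-2,2-dimethyl-2H-chromene F5, whose bromine sits para to the ring oxygen. Chromone 9 is then zincated at C2 (TMPZnCl·LiCl, MgCl2, THF) to [5,7-bis(methoxymethoxy)-4-oxo-4H-chromen-2-yl]zinc chloride F6, which is not isolated. Negishi coupling of F6 with F5 (Pd(OAc)2, SPhos, THF, 50 °C, zerovalent palladium formed in situ) should give 12.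

**Step 6.** Methanol or chloride may add across the styrene-like C3=C4 bond, or ring D may open, during the acid exposure needed to solvolyse three acetals. The fallback sets out from 12 and comes back at 13. The acetals are not solvolysed but exchanged: Me3SiOSO2CF3 and 2,2′-bipyridine in MeCN at 0 °C should convert the three aryl MOM ethers, in a medium free of protic acid, into 2-{2,2-dimethyl-8-[(trimethylsilyl)oxy]-2H-chromen-6-yl}-5,7-bis[(trimethylsilyl)oxy]-4H-chromen-4-one F7. Treatment of the mixture with K2CO3 in MeOH at rt then removes the silyl groups to give 13.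

**Step 2.** Dehydrochlorination of the tertiary propargylic chloride may outrun substitution at the hindered ortho-substituted phenoxide and leave the phenol unconverted. The fallback sets out from 2 and comes back at 7, replacing O-alkylation and Claisen rearrangement by a direct chromenylation. Compound 2 is heated with 3-methylbut-2-enal (CC(C)=CC=O) and Ti(OEt)4 in toluene at reflux. Ortho-selective condensation of the titanium phenoxide at the one free ortho carbon, with loss of water, should give quinone methide 6 directly, which closes to 7. Compounds 4 and 5 are bypassed and no compound outside the list is made (F0).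

**Further compounds**

F1 | step 5 | 4-bromo-2-(methoxymethoxy)phenol | COCOc1cc(Br)ccc1O
F2 | step 5 | 4-bromo-2-(methoxymethoxy)-1-[(2-methylbut-3-yn-2-yl)oxy]benzene | COCOc1cc(Br)ccc1OC(C)(C)C#C
F3 | step 5 | 4-bromo-2-(methoxymethoxy)-6-(3-methylbuta-1,2-dien-1-yl)phenol | COCOc1cc(Br)cc(C=C=C(C)C)c1O
F4 | step 5 | (6Z)-4-bromo-2-(methoxymethoxy)-6-(3-methylbut-2-en-1-ylidene)cyclohexa-2,4-dien-1-one | CC(C)=C/C=C1/C=C(Br)C=C(OCOC)C1=O
F5 | step 5 | 6-bromo-8-(methoxymethoxy)-2,2-dimethyl-2H-chromene | CC1(C)C=Cc2cc(Br)cc(OCOC)c2O1
F6 | step 5 | [5,7-bis(methoxymethoxy)-4-oxo-4H-chromen-2-yl]zinc chloride | O=c1cc([Zn]Cl)oc2cc(OCOC)cc(OCOC)c12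
F7 | step 6 | 2-{2,2-dimethyl-8-[(trimethylsilyl)oxy]-2H-chromen-6-yl}-5,7-bis[(trimethylsilyl)oxy]-4H-chromen-4-one | CC1(C)C=Cc2cc(-c3cc(=O)c4c(O[Si](C)(C)C)cc(O[Si](C)(C)C)cc4o3)cc(O[Si](C)(C)C)c2O1
F0 | step 2 | none | none
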